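(The rate constants were set for the occasion; the flask was simulated.)

**The vessel.** A closed, stirred vessel receives the same substrate and partner in each of the runs, which differ in the protic impurity they carry.

    crystals ⇌ product, rate k1*(cs1 - [product]) while solid is left; crystals form when [product] > cs1 (cs1 = 1.1 mM, k1 = 0.768 s⁻¹)
    substrate + partner → product, rate k2*[substrate]*[partner]^0.5 (k2 = 0.335 M⁻⁰·⁵ s⁻¹)
    partner + protic impurity → quenched reagent (k3 = 2090 M⁻¹ s⁻¹)

common to all: substrate 0.0020 M; partner 8.00 mM; time 80 s
- grey: protic impurity 0.0120 mM
- red: protic impurity 0.0250 mM
- amber: protic impurity 0.0500 mM
- green: protic impurity 0.100 mM
- teal: protic impurity 0.200 mM

- amount of product at the end, in percent of the substrate charged for grey, red, amber, green, teal, in this order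
- the shape of the row from first to last (falls all the way / falls, then rises / rises, then falls / rises all the way / hardly changes)

- what is said of product includes crystals
- crystals is a solid; its amount is given per volume of the solution
- "hardly changes" means that all values lie within two and a half points (for a concentration: within two and a half percent of the largest)
- run time (grey): 80 s

**One impurity molecule.** Follow a molecule of protic impurity. Among partner at its charge it lasts about 0.0598 s, while a substrate molecule lasts about 33.4 s, so the quench ends far sooner. But at the start in grey, product formation uses partner at just 0.30 of the quench's rate, which looks alarming. The rate misleads, though: the quench takes one partner per impurity molecule, and teal's impurity charge is 2.50 % of the partner.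

**First estimate.** Partner is in excess, so substrate decays in a pseudo-first-order way. Let N be the number of lifetimes in the run. With partner held at its charge, N is 2.40, and 9.10 % of the substrate remains.

**An objection.** Partner doesn't stay put: substrate can consume a quarter of it. So we take B, the partner level with 0.5 of the substrate's charge spent, which is 7.00 mM. Then N becomes 2.24, and the fraction left is 10.6 %, a yield of 89.4 %. Crystals raise a second doubt, since the substrate's charge is larger than the solubility 1.1 mM. But the rate of product formation contains no product, and crystals are counted as product.

**The toll.** With order 0.5 in partner, a small relative cut in partner cuts the substrate's decay rate by 0.5 of that relative size. Multiplying the fraction left by N and dividing by 2B gives the toll, the yield lost, as a fraction of the substrate charged, per unit of impurity charged: 0.0170 mM⁻¹. For teal that is 0.34 percentage points.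

**The forecast.** It gave 89 %, 88.95 %, 88.9 %, 88.8 % and 88.6 %, hardly changes, holding that "Crystallisation only moves product between solution and solid". Its first figure lies lower than our 89.4 %.

**The result.** The flasks give 89.0 %, 89.0 %, 88.9 %, 88.8 % and 88.6 %: hardly changes. Substrate left at the end reads 11.0 % in grey and 11.4 % in teal. The toll on the step from grey's impurity charge to teal's is 0.32 points, and the row falls 0.4 points from grey to teal. For grey the toll is 0.02 points, and the quench makes no visible difference to grey's 89.0 %.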